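The quinone ring (C1 carbonyl, C2 hydroxyl, C3 henicosyl, C4 carbonyl, C5 methoxy, C6 hydrogen) is an oxidised 5-alkylresorcinol: the chain on C3, the hydrogen on C6 and the meta-related oxygens on C1 and C5 are the signature the key step exploits. Everything rests on disconnecting ring bond C2–C3. An intramolecular aldol of the open-chain methyl 3,5,7-trioxooctacosanoate (a behenoyl-capped tetraketide ester) joins its ester-activated C2 to the C7 ketone and, after dehydration and enolisation, delivers the complete resorcylate ring in one operation. The retained ester then differentiates the two phenols before it is excised; two oxidations add the C4 and C2 oxygens.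

Key step: step 3

Remark: methyl 3,5-dioxohexanoate is taken as a catalogue chemical; the transient stereocentres of the cyclic aldol intermediate are left undefined because aromatisation erases them. The target has no stereocentre.

Step 1
Reactants: 1 docosanoic acid
Product: 3 N-methoxy-N-methyldocosanamide, via 1-docosanoylimidazole 2 (not isolated)
Conditions: CDI, THF, 45 °C; then MeNHOMe·HCl, rt
Reagents that add atoms: N,O-dimethylhydroxylamine hydrochloride, CNOC.Cl; 1,1'-carbonyldiimidazole, O=C(n1ccnc1)n1ccnc1 (imidazolyl group of 2 only)
Why: Acyl-imidazole activation followed by aminolysis is a standard Weinreb amide synthesis, and the saturated chain offers no competing reactive site.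

Step 2
Reactants: 3 N-methoxy-N-methyldocosanamide; 4 methyl 3,5-dioxohexanoate
Product: 5 methyl 3,5,7-trioxooctacosanoate
Conditions: 4 (1.3 equiv), LiN(iPr)2 (4.0 equiv), THF, 0 °C; then 3 (1.0 equiv), −20 → 0 °C; cold 1 M HCl to pH 4
Reagents that add atoms: none
Why: This is a Claisen-type C-acylation (Weinreb ketone synthesis) at the terminal C6 carbanion, the last-formed and most nucleophilic site of the 2,4,6-trianion, and the chelated tetrahedral adduct should prevent over-addition and proton transfer from the product until the quench.

Step 3
Reactants: 5 methyl 3,5,7-trioxooctacosanoate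
Product: 7 methyl 2,4-dihydroxy-6-henicosylbenzoate, via hydroxycyclohexanedione aldol adduct 6 (not isolated)
Conditions: K2CO3, MeOH–CH2Cl2 (1:1), rt; then HCl in MeOH, rt
Reagents that add atoms: none
Why: Carbonate in methanol reversibly forms the enolate at C2 (octacosanoate numbering, between the ester and the C3 ketone), which adds to the C7 ketone to give cyclic aldol 6; acid then dehydrates 6 and the two remaining ketones enolise, so the sequence ends irreversibly in the benzene ring. The closest known reaction type is the biomimetic base-mediated aldol aromatisation of 3,5,7-triketo esters to β-resorcylates. The single carbocycle closes in a 6-(enolendo)-exo-trig mode through the C2=C3 enolate (6-(enolexo) if the ester enolate form is drawn), and the new C2–C7 bond becomes ring bond C2–C3 of the quinone. No stereocentre is set: the two centres of 6 form unselectively and vanish on aromatisation. The step needs C2-to-C7 aldol closure to beat C6-to-C1 Claisen closure (to the docosanoylphloroglucinol) and O5-to-C1 lactonisation (to the hydroxypyranone). The substrate secures this because the C7 dialkyl ketone is a far better electrophile than the methyl ester, whose methoxide is a poor leaving group, and in methanol both acyl-transfer paths are reversible while aromatisation drains the aldol path.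

Step 4
Reactants: 7 methyl 2,4-dihydroxy-6-henicosylbenzoate
Product: 8 methyl 2-henicosyl-6-hydroxy-4-methoxybenzoate
Conditions: MeI (1.05 equiv), K2CO3 (1.1 equiv), acetone, 40 °C
Reagents that add atoms: iodomethane, CI
Why: This is a Williamson etherification in which the 2-hydroxyl, hydrogen-bonded to and flanked by the ester carbonyl, should stay untouched while the more acidic, unhindered para 4-hydroxyl is methylated.

Step 5
Reactants: 8 methyl 2-henicosyl-6-hydroxy-4-methoxybenzoate
Product: 10 3-henicosyl-5-methoxyphenol, via 2-henicosyl-6-hydroxy-4-methoxybenzoic acid 9 (not isolated)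
Conditions: KOH, DMSO–H2O (4:1), 120 °C; then 2 M HCl, 80 °C
Reagents that add atoms: potassium hydroxide, [K+].[OH-] (carboxyl oxygen of 9 only)
Why: Saponification of the hindered ester is followed by protodecarboxylation of the electron-rich salicylic acid (ipso protonation ortho and para to oxygen donors), the usual fate of β-resorcylic acids, and the aryl methyl ether is inert to hydroxide.

Step 6
Reactants: 10 3-henicosyl-5-methoxyphenol
Product: 11 2-henicosyl-6-methoxy-1,4-benzoquinone
Conditions: (KSO3)2NO (Fremy's salt, 2.5 equiv), KH2PO4 buffer, H2O–CH2Cl2, methyltrioctylammonium chloride (cat.), rt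
Reagents that add atoms: potassium nitrosodisulfonate, [O]N(S(=O)(=O)[O-])S(=O)(=O)[O-].[K+].[K+]
Why: In this Teuber oxidation the phenoxyl radical should couple with a second nitroxyl radical at the only para position (quinone C4, between methoxy and chain) and lose imidodisulfonate to give the p-quinone, with phase transfer carrying the oxidant to the waxy substrate.

Step 7
Reactants: 11 2-henicosyl-6-methoxy-1,4-benzoquinone
Product: 12 3-henicosyl-5-methoxybenzene-1,2,4-triyl triacetate
Conditions: Ac2O, BF3·OEt2, 40 °C
Reagents that add atoms: acetic anhydride, CC(=O)OC(C)=O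
Why: In this Thiele–Winter acetoxylation the methoxy group deactivates its own double bond as a vinylogous ester, so acetate should add at C2 (quinone numbering), the β-carbon of the C4 carbonyl on the methoxy-free double bond, before enolisation and peracetylation.

Step 8
Reactants: 12 3-henicosyl-5-methoxybenzene-1,2,4-triyl triacetate
Product: 14 3-henicosyl-2-hydroxy-5-methoxy-1,4-benzoquinone (CNP0317656.0), via 3-henicosyl-5-methoxybenzene-1,2,4-triol 13 (not isolated)
Conditions: K2CO3, degassed MeOH–THF, N2, rt; then 1 M HCl to pH 3; air, rt
Reagents that add atoms: none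
Why: Base-catalysed methanolysis of the aryl acetates frees the hydroxyhydroquinone, whose autoxidation across the para C1 and C4 oxygens gives the only p-quinone the C5 methoxy allows and leaves the C2 oxygen as the hydroxyl, while deacetylation under nitrogen and oxidation after acidification keep the base-labile methoxyquinone away from base.

Compound list
1 | docosanoic acid (behenic acid) | CCCCCCCCCCCCCCCCCCCCCC(=O)O | starting material
2 | 1-docosanoylimidazole | CCCCCCCCCCCCCCCCCCCCCC(=O)n1ccnc1 | intermediate (not isolated)
3 | N-methoxy-N-methyldocosanamide | CCCCCCCCCCCCCCCCCCCCCC(=O)N(C)OC | intermediate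
4 | methyl 3,5-dioxohexanoate | CC(=O)CC(=O)CC(=O)OC | starting material
5 | methyl 3,5,7-trioxooctacosanoate | CCCCCCCCCCCCCCCCCCCCCC(=O)CC(=O)CC(=O)CC(=O)OC | intermediate
6 | methyl 2-henicosyl-2-hydroxy-4,6-dioxocyclohexane-1-carboxylate (mixture of diastereomers and enol tautomers, centres undefined) | CCCCCCCCCCCCCCCCCCCCCC1(O)CC(=O)CC(=O)C1C(=O)OC | intermediate (not isolated)
7 | methyl 2,4-dihydroxy-6-henicosylbenzoate | CCCCCCCCCCCCCCCCCCCCCc1cc(O)cc(O)c1C(=O)OC | intermediate
8 | methyl 2-henicosyl-6-hydroxy-4-methoxybenzoate | CCCCCCCCCCCCCCCCCCCCCc1cc(OC)cc(O)c1C(=O)OC | intermediate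
9 | 2-henicosyl-6-hydroxy-4-methoxybenzoic acid | CCCCCCCCCCCCCCCCCCCCCc1cc(OC)cc(O)c1C(=O)O | intermediate (not isolated)
10 | 3-henicosyl-5-methoxyphenol | CCCCCCCCCCCCCCCCCCCCCc1cc(O)cc(OC)c1 | intermediate
11 | 2-henicosyl-6-methoxy-1,4-benzoquinone | CCCCCCCCCCCCCCCCCCCCCC1=CC(=O)C=C(OC)C1=O | intermediate
12 | 3-henicosyl-5-methoxybenzene-1,2,4-triyl triacetate | CCCCCCCCCCCCCCCCCCCCCc1c(OC(C)=O)c(OC(C)=O)cc(OC)c1OC(C)=O | intermediate
13 | 3-henicosyl-5-methoxybenzene-1,2,4-triol | CCCCCCCCCCCCCCCCCCCCCc1c(O)c(O)cc(OC)c1O | intermediate (not isolated)
14 | 3-henicosyl-2-hydroxy-5-methoxy-1,4-benzoquinone (no stereocentres) | CCCCCCCCCCCCCCCCCCCCCC1=C(O)C(=O)C=C(OC)C1=O | target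

Total step count: 8. Longest linear sequence: 8 steps (1 to 14).

Steps most likely to fail

Step 3. The acyl-transfer closures (Claisen closure onto the ester, lactonisation of the C5 enol oxygen onto the ester) or retro-Claisen cleavage of the chain may outrun the aldol closure. The fallback sets out from 3 and masks the ester so that only the aldol mode is open. Commercial 2,2,6-trimethyl-4H-1,3-dioxin-4-one is acetylated at its methyl group (LiN(SiMe3)2, acetyl chloride, THF, −78 °C) to 2,2-dimethyl-6-(2-oxopropyl)-4H-1,3-dioxin-4-one F1. Its dianion (LiN(iPr)2, THF) is C-acylated by 3 at the terminal carbon to give 6-(2,4-dioxopentacosyl)-2,2-dimethyl-4H-1,3-dioxin-4-one F2. Triethylamine in CH2Cl2 should then close the same carbon–carbon bond (dioxinone C5 onto the chain ketone) and, after dehydration, give 5-henicosyl-7-hydroxy-2,2-dimethyl-4H-benzo[d][1,3]dioxin-4-one F3. Methanolysis (K2CO3, MeOH) opens the acetonide lactone with loss of acetone and comes back to the route at 7.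

Step 7. Conjugate addition of acetate to the 2,6-disubstituted quinone may be slow, so that acid-induced exchange of the methoxy group or addition on the methoxy-bearing double bond competes. The fallback sets out from 11. Weitz–Scheffer epoxidation (tBuOOH, DBU, CH2Cl2, 0 °C) of the more electrophilic, methoxy-free C2=C3 double bond should give racemic 1-henicosyl-3-methoxy-7-oxabicyclo[4.1.0]hept-3-ene-2,5-dione F4. Acid-mediated epoxide isomerisation (cold concentrated H2SO4 or silica gel), with loss of the C2 hydrogen and opening of the C3–O bond, comes back to the route directly at 14, bypassing 12 and 13.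

Step 2. Proton transfer from the α-methylene of the amide to the strongly basic trianion, poor solubility of the C22 amide at low temperature, or premature cyclisation of the triketo ester during the acidic quench may erode the acylation. The fallback sets out from 3 and builds the chain from the other end. Acylation of the dilithio dianion of acetylacetone (LiN(iPr)2, THF, 0 °C) by 3 gives heptacosane-2,4,6-trione F5. Its trianion (LiN(iPr)2, 3 equiv) is carboxylated at the methyl terminus with CO2 to give 3,5,7-trioxooctacosanoic acid F6. Cold, brief esterification with Me3SiCHN2 in toluene–MeOH comes back to the route at 5.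

Further compounds
F1 | step 3 | 2,2-dimethyl-6-(2-oxopropyl)-4H-1,3-dioxin-4-one | CC(=O)CC1=CC(=O)OC(C)(C)O1
F2 | step 3 | 6-(2,4-dioxopentacosyl)-2,2-dimethyl-4H-1,3-dioxin-4-one | CCCCCCCCCCCCCCCCCCCCCC(=O)CC(=O)CC1=CC(=O)OC(C)(C)O1
F3 | step 3 | 5-henicosyl-7-hydroxy-2,2-dimethyl-4H-benzo[d][1,3]dioxin-4-one | CCCCCCCCCCCCCCCCCCCCCc1cc(O)cc2OC(C)(C)OC(=O)c12
F4 | step 7 | 1-henicosyl-3-methoxy-7-oxabicyclo[4.1.0]hept-3-ene-2,5-dione (racemic) | CCCCCCCCCCCCCCCCCCCCCC12OC1C(=O)C=C(OC)C2=O
F5 | step 2 | heptacosane-2,4,6-trione | CCCCCCCCCCCCCCCCCCCCCC(=O)CC(=O)CC(C)=O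
F6 | step 2 | 3,5,7-trioxooctacosanoic acid | CCCCCCCCCCCCCCCCCCCCCC(=O)CC(=O)CC(=O)CC(=O)O
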